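Ring A of sarothralin is a benzoylphloroglucinol: its benzoyl-bearing carbon lies between two oxygenated ring carbons and para to a third, the pattern of a folded triketo ester. The route cuts the ring A bond between the benzoyl-bearing carbon and the hydroxylated carbon next to the CH2 bridge. In one operation Mg(OMe)2 opens a 4-(methoxymethoxy)-6-phenacyl-2-pyranone that already carries ring B on a CH2 group at C3, and the phenacyl carbon is acylated by the former lactone carbonyl. This closes ring A with the para oxygen still masked. The precursor comes from triacetic acid lactone, methyl benzoate and isobutyrylfilicinic acid; prenylation and acetal removal finish the synthesis.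

Key step: step 5

Assumption: ring A is the benzoylphloroglucinol ring and ring B the acylfilicinic acid ring, written throughout as the dienol tautomer of the target SMILES. "(ring B)methyl" means [2,6-dihydroxy-3,3-dimethyl-5-(2-methylpropanoyl)-4-oxocyclohexa-1,5-dien-1-yl]methyl. The target has no stereocentre; the only geometric element in the route is the enol ether of 10.

Step 1
Reactants: 1 4-hydroxy-6-methyl-2H-pyran-2-one; 2 methyl benzoate
Product: 4 4-hydroxy-6-(2-oxo-2-phenylethyl)-2H-pyran-2-one, via dilithiated pyranone 3 (not isolated)
Conditions: LiN(iPr)2 (3.2 equiv), THF–DMPU, −78 °C; then 2, −78 to 0 °C; aq. HCl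
Reagents that add atoms: none
Why: Claisen-type acylation of a 1,3-dicarbonyl dianion, in which the second deprotonation creates the 6-CH2 carbanion as the most basic and therefore reacting site, the ester cannot enolise, and the third equivalent of base holds the more acidic product as its enolate so that over-addition is stopped.

Step 2
Reactants: 5 phloroisobutyrophenone [2-methyl-1-(2,4,6-trihydroxyphenyl)propan-1-one]
Product: 6 isobutyrylfilicinic acid [3,5-dihydroxy-6,6-dimethyl-2-(2-methylpropanoyl)cyclohexa-2,4-dien-1-one]
Conditions: MeI (2.2 equiv), NaOMe (3 equiv), MeOH, 0 °C to rt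
Reagents that add atoms: iodomethane, CI
Why: Dearomatising geminal C-methylation of an acylphloroglucinol anion, in which the two free ring carbons of 5 are equivalent, so only the degree of methylation needs control and the mono- and trimethyl by-products are expected to be removable by chromatography.

Step 3
Reactants: 6 isobutyrylfilicinic acid; 4 4-hydroxy-6-(2-oxo-2-phenylethyl)-2H-pyran-2-one
Product: 8 4-hydroxy-6-(2-oxo-2-phenylethyl)-3-[(ring B)methyl]-2H-pyran-2-one, via ring B Mannich base 7 (not isolated)
Conditions: [Me2N=CH2]I (1.05 equiv), MeCN, rt; then 4 (1.1 equiv), NaOAc, 60 °C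
Reagents that add atoms: N,N-dimethylmethyleneiminium iodide, C=[N+](C)C.[I-]
Why: Mannich reaction followed by elimination and Michael addition, in which the only free ring B carbon is aminomethylated to 7, warming with acetate releases dimethylamine to give a 2-methylene-1,3-dione, and this is captured by C3 of the 4-hydroxypyranone, its most nucleophilic carbon, while forming the Mannich base on ring B first keeps the iminium ion away from the phenacyl CH2 and limits symmetrical dimers.

Step 4
Reactants: 8 4-hydroxy-6-(2-oxo-2-phenylethyl)-3-[(ring B)methyl]-2H-pyran-2-one
Product: 9 4-(methoxymethoxy)-6-(2-oxo-2-phenylethyl)-3-[(ring B)methyl]-2H-pyran-2-one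
Conditions: MOMCl (1.05 equiv), iPr2NEt (1.1 equiv), CH2Cl2, −40 to 0 °C
Reagents that add atoms: chloromethyl methyl ether, COCCl
Why: O-alkoxymethylation of a vinylogous acid, in which the pyranone 4-hydroxyl is expected to be at least as acidic as ring B and much less hindered, so its oxide should take the hard chloromethyl ether on oxygen, whereas the ring B enolate, with charge spread over four oxygens, chelated to the isobutyryl carbonyl and flanked by fully substituted carbons, is a much weaker O-nucleophile.

Step 5
Reactants: 9 4-(methoxymethoxy)-6-(2-oxo-2-phenylethyl)-3-[(ring B)methyl]-2H-pyran-2-one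
Product: 11 [2,6-dihydroxy-4-(methoxymethoxy)-3-((ring B)methyl)phenyl](phenyl)methanone, via ring-opened methyl ester 10 (not isolated)
Conditions: Mg(OMe)2 (6 equiv), MeOH–THF, 65 °C; cold 0.5 M HCl work-up
Reagents that add atoms: none
Why: Methoxide from Mg(OMe)2 adds to the lactone carbonyl (pyranone C2) and the ring opens to ester 10, whose enol ether is E (ester and acetal oxygen trans, ester and diketone chain cis, as fixed by the ring); the phenacyl carbon, now the central carbon of a magnesium-chelated β-diketone, attacks the ester, methoxide leaves and the cyclohexenedione enolises to the arene. The closest known reaction type is the Mg(OMe)2-induced Claisen recyclisation of 6-(2-oxoalkyl)-4-oxy-2-pyranones and of 3,5,7-triketo esters to acylphloroglucinols. Ring A closes in a 6-(enolexo)-exo-trig Dieckmann-type acylation that joins the benzoyl-bearing carbon to the hydroxyl carbon next to the bridge carbon. No stereocentre is created, and the one geometric requirement, the cis relation of ester and chain, is inherited from the pyranone. C-acylation has to beat aldol closure onto the benzoyl carbonyl and O-cyclisation onto C4: the carbon alpha to the ester is a fully substituted enol ether carbon without hydrogen and cannot act as aldol donor, the chelate directs reaction to carbon, and aromatisation makes the Claisen path irreversible. The acetal stops the pyranone from expelling ring B by retro-Michael cleavage and ends para to the benzoyl group, so only the two ortho hydroxyls emerge free; the excess base carries ring B as its magnesium enolate.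

Step 6
Reactants: 11 [2,6-dihydroxy-4-(methoxymethoxy)-3-((ring B)methyl)phenyl](phenyl)methanone; 12 prenyl bromide (1-bromo-3-methylbut-2-ene)
Product: 13 [2-hydroxy-4-(methoxymethoxy)-6-(3-methylbut-2-enyloxy)-3-((ring B)methyl)phenyl](phenyl)methanone
Conditions: K2CO3 (2.5 equiv), 12 (1.05 equiv), acetone, rt
Reagents that add atoms: none
Why: Williamson etherification, in which the ring B enolate formed first is a delocalised, hindered and weak nucleophile, so the halide should be taken by the ring A phenoxide at the hydroxyl next to the ring C–H, because the other ortho hydroxyl is flanked by the bridge carbon and hydrogen-bonded to ring B, the para oxygen is blocked, and the remaining chelated hydroxyl resists a second alkylation.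

Step 7
Reactants: 13 [2-hydroxy-4-(methoxymethoxy)-6-(3-methylbut-2-enyloxy)-3-((ring B)methyl)phenyl](phenyl)methanone
Product: 14 sarothralin
Conditions: HCl (ca. 1 M), MeOH–THF, rt
Reagents that add atoms: none
Why: Acid-catalysed transacetalisation of the aryl methoxymethyl ether to methanol, which proceeds through the methoxymethyl oxocarbenium ion far more readily than the prenyl ether ionises, so mild monitored conditions should spare the prenyl group, while methanol removes the C1 unit as dimethoxymethane and keeps it from bridging the free ring A position.

Compound list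
number | name | SMILES with stereochemistry | role
1 | 4-hydroxy-6-methyl-2H-pyran-2-one (triacetic acid lactone) | CC1=CC(O)=CC(=O)O1 | starting material
2 | methyl benzoate | COC(=O)c1ccccc1 | starting material
3 | dilithiated pyranone (dilithium salt of the O4,C7-dianion of 1) | [Li+].[Li+].[CH2-]C1=CC([O-])=CC(=O)O1 | intermediate
4 | 4-hydroxy-6-(2-oxo-2-phenylethyl)-2H-pyran-2-one | O=C(CC1=CC(O)=CC(=O)O1)c1ccccc1 | intermediate
5 | phloroisobutyrophenone | CC(C)C(=O)c1c(O)cc(O)cc1O | starting material
6 | isobutyrylfilicinic acid | CC(C)C(=O)C1=C(O)C=C(O)C(C)(C)C1=O | intermediate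
7 | ring B Mannich base, 4-[(dimethylamino)methyl]-3,5-dihydroxy-6,6-dimethyl-2-(2-methylpropanoyl)cyclohexa-2,4-dien-1-one | CC(C)C(=O)C1=C(O)C(CN(C)C)=C(O)C(C)(C)C1=O | intermediate
8 | 4-hydroxy-6-(2-oxo-2-phenylethyl)-3-[(ring B)methyl]-2H-pyran-2-one | O=C(CC1=CC(O)=C(CC2=C(O)C(C)(C)C(=O)C(C(=O)C(C)C)=C2O)C(=O)O1)c1ccccc1 | intermediate
9 | 4-(methoxymethoxy)-6-(2-oxo-2-phenylethyl)-3-[(ring B)methyl]-2H-pyran-2-one (key-step precursor) | O=C(CC1=CC(OCOC)=C(CC2=C(O)C(C)(C)C(=O)C(C(=O)C(C)C)=C2O)C(=O)O1)c1ccccc1 | intermediate
10 | methyl (2E)-3-(methoxymethoxy)-5,7-dioxo-7-phenyl-2-[(ring B)methyl]hept-2-enoate | COC(=O)/C(CC1=C(O)C(C)(C)C(=O)C(C(=O)C(C)C)=C1O)=C(/OCOC)CC(=O)CC(=O)c1ccccc1 | intermediate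
11 | [2,6-dihydroxy-4-(methoxymethoxy)-3-((ring B)methyl)phenyl](phenyl)methanone (key-step product) | COCOc1cc(O)c(C(=O)c2ccccc2)c(O)c1CC1=C(O)C(C)(C)C(=O)C(C(=O)C(C)C)=C1O | intermediate
12 | prenyl bromide | CC(C)=CCBr | starting material
13 | [2-hydroxy-4-(methoxymethoxy)-6-(3-methylbut-2-enyloxy)-3-((ring B)methyl)phenyl](phenyl)methanone | CC(C)=CCOc1cc(OCOC)c(CC2=C(O)C(C)(C)C(=O)C(C(=O)C(C)C)=C2O)c(O)c1C(=O)c1ccccc1 | intermediate
14 | sarothralin, [2,4-dihydroxy-6-(3-methylbut-2-enyloxy)-3-((ring B)methyl)phenyl](phenyl)methanone | CC(C)=CCOc1cc(O)c(CC2=C(O)C(C)(C)C(=O)C(C(=O)C(C)C)=C2O)c(O)c1C(=O)c1ccccc1 | target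

Total step count: 7. Longest linear sequence: 6 steps (step 1 or step 2, then steps 3 to 7).

Steps most likely to fail

Step 5 is the riskiest. The lactone, deactivated by the phenacyl enolate, may fail to open. Methoxide may exchange the acetal-bearing oxygen substituent at C4 before ring opening. The diketone oxygen may cyclise onto C4 in place of the carbon onto the ester. Ring B may also be lost by retro-Michael fragmentation once the ring A phenoxide exists. The fallback makes ring A by electrophilic aromatic substitution and attaches ring B afterwards; it sets out from compound 6. Phloroglucinol is C-benzoylated (PhCOCl, AlCl3, PhNO2; Friedel–Crafts acylation) to 2,4,6-trihydroxybenzophenone F1. Its unchelated para hydroxyl is alkylated (MOMCl, iPr2NEt) to 2,6-dihydroxy-4-(methoxymethoxy)benzophenone F2. Compound 6 is converted into Mannich base 7 as in step 3 and warmed with an excess of F2, whose two free ring positions are equivalent, so that the ring B enone is captured ortho to a hydroxyl. This returns to the route at compound 11.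

Step 4 comes second. Site selectivity of the O-alkylation may be lost, with alkylation of ring B enol oxygens or double alkylation. The fallback installs the acetal before ring B is present; it sets out from compound 4. MOMCl and iPr2NEt should give 4-(methoxymethoxy)-6-(2-oxo-2-phenylethyl)-2H-pyran-2-one F3 without any competing acidic site. The same Mg(OMe)2 recyclisation on this simpler substrate should give F2, and coupling of F2 with Mannich base 7 (from 6, as in step 3) returns to the route at compound 11.

Step 6 comes third. Alkylation may stray to the ring B enolate on oxygen or carbon, to the hindered ortho hydroxyl, or occur twice. The fallback prenylates before ring B is attached; it sets out from compound 4, which gives F2 through F3 as above. The two hydroxyls of F2 are equivalent, so K2CO3 and one equivalent of 12 in acetone should give 2-hydroxy-4-(methoxymethoxy)-6-(3-methylbut-2-enyloxy)benzophenone F4. F4 is then joined to Mannich base 7 (from 6). Bridging is expected ortho to the remaining hydroxyl, but the regioisomer bridged between the two ether oxygens may form and would have to be removed by chromatography. This returns to the route at compound 13.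

Further compounds
F1 | step 5 | 2,4,6-trihydroxybenzophenone | O=C(c1ccccc1)c1c(O)cc(O)cc1O
F2 | step 5 | 2,6-dihydroxy-4-(methoxymethoxy)benzophenone | COCOc1cc(O)c(C(=O)c2ccccc2)c(O)c1
F3 | step 4 | 4-(methoxymethoxy)-6-(2-oxo-2-phenylethyl)-2H-pyran-2-one | COCOC1=CC(=O)OC(CC(=O)c2ccccc2)=C1
F4 | step 6 | 2-hydroxy-4-(methoxymethoxy)-6-(3-methylbut-2-enyloxy)benzophenone | COCOc1cc(O)c(C(=O)c2ccccc2)c(OCC=C(C)C)c1
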